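Atom numbers are germacrane numbers of the target: ring C1–C10, lactone O on C6, C7=C11, C12=O, C13 = CH2OAc, C14/C15 methyls.
Cuts: the two ester C–O bonds; then the ring bond C3–C4 together with C5–H, which opens the ten-membered ring to a butenolide with a propynyl group on C6 and, on C7, a chain ending in the C3 aldehyde; then the lactone C–O, C7–C8 and C11–C13 bonds, leaving a 4-silyloxy-2,5-diynoate, a Z-homoallylic Grignard reagent and formaldehyde.
Forward: the butenolide is built first (steps 8–10) and the carbocycle is closed last by a nickel-catalysed reductive alkyne–aldehyde coupling (step 12), followed by the two acylations.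
This closure is possible because C3 is a carbinol allylic to the E-C4(CH3)=C5 olefin inside the ring (the retron of alkyne + aldehyde + hydride), and because the planar butenolide ring (O–C6–C7=C11–C12) and the Z-C1=C10 olefin hold the chain ends near each other.
Stereochemistry: C6 (R) from a zinc–ProPhenol alkynylation; C3 (S) by 1,4-induction from C6 in the ring closure; Z-C1=C10 copied from the ring of 2,3-dihydrofuran; E-C4=C5 from cis addition of H and C3 to the alkyne.

Key step: step 12

Assumption: the (S,S) antipode of the ProPhenol ligand is taken to give the 4R carbinol 13; if the sense is the opposite, the (R,R) ligand is used and nothing else changes.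

Step 1
Reactants: 1 2,3-dihydrofuran
Product: 4 (Z)-4-iodopent-3-en-1-ol, via 5-lithio-2,3-dihydrofuran 2 (not isolated), via alkenyl(methyl)cuprate 3 (not isolated)
Conditions: t-BuLi, THF, −78 → 0 °C; Me2CuLi (from MeLi, CuBr·SMe2), Et2O/Me2S, −40 → 20 °C; I2, −78 → 0 °C
Reagents that add atoms: methyllithium, [Li]C; iodine, II
Why: α-Lithiation of the enol ether, ate-complex formation and 1,2-metalate rearrangement of the α-alkoxyalkenyl cuprate (methyl moves from copper to carbon with inversion as the ring C–O bond breaks) should leave copper cis to the hydroxyethyl arm, and iodinolysis with retention then gives the Z iodide, so the later ring-cis C1=C10 geometry is taken from the five-membered ring.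

Step 2
Reactants: 4 (Z)-4-iodopent-3-en-1-ol
Product: 5 (Z)-tert-butyl[(4-iodopent-3-en-1-yl)oxy]dimethylsilane
Conditions: TBSCl, imidazole, DMF, 0 °C → rt
Reagents that add atoms: tert-butyldimethylsilyl chloride, CC(C)(C)[Si](C)(C)Cl
Why: Standard silylation of the primary alcohol gives an ether that tolerates the organolithium and Grignard steps and is removed later with acid.

Step 3
Reactants: 5 (Z)-tert-butyl[(4-iodopent-3-en-1-yl)oxy]dimethylsilane
Product: 7 (Z)-6-(tert-butyldimethylsilyloxy)-3-methylhex-3-en-1-ol, via alkenyllithium 6 (not isolated)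
Conditions: t-BuLi (2.1 equiv), Et2O, −78 °C; oxirane, BF3·OEt2, −78 °C
Reagents that add atoms: oxirane, C1CO1
Why: Iodine–lithium exchange with retention of olefin geometry, then BF3-assisted SN2 opening of oxirane by the alkenyllithium, should add the two-carbon arm (future C9–C8) without touching the Z olefin.

Step 4
Reactants: 7 (Z)-6-(tert-butyldimethylsilyloxy)-3-methylhex-3-en-1-ol
Product: 8 (Z)-[(6-bromo-4-methylhex-3-en-1-yl)oxy](tert-butyl)dimethylsilane
Conditions: CBr4, PPh3, CH2Cl2, 0 °C
Reagents that add atoms: carbon tetrabromide, BrC(Br)(Br)Br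
Why: Appel bromination of the primary alcohol (SN2 on the alkoxyphosphonium ion) is neutral and should leave the silyl ether and the olefin alone.

Step 5
Reactants: 9 but-2-yn-1-ol
Product: 10 but-2-ynal
Conditions: MnO2, CH2Cl2, rt; filtered solution used directly
Reagents that add atoms: none
Why: Heterogeneous MnO2 oxidation of a propargylic alcohol stops at the aldehyde, and the volatile ynal is carried on in solution.

Step 6
Reactants: 10 but-2-ynal, 11 methyl propiolate
Product: 13 methyl (4R)-4-hydroxyhepta-2,5-diynoate, via zinc alkynylide 12 (not isolated)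
Conditions: (S,S)-ProPhenol (20 mol %), Me2Zn, Ph3P=O (40 mol %), toluene, 4 °C; aq NH4Cl
Reagents that add atoms: none
Why: Dinuclear zinc–ProPhenol-catalysed addition of the zinc alkynylide of methyl propiolate to the ynal (asymmetric aldehyde alkynylation) should set the future C6 centre as 4R, the chiral pocket choosing the aldehyde face.

Step 7
Reactants: 13 methyl (4R)-4-hydroxyhepta-2,5-diynoate
Product: 14 methyl (4R)-4-(triethylsilyloxy)hepta-2,5-diynoate
Conditions: TESOTf, 2,6-lutidine, CH2Cl2, −78 °C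
Reagents that add atoms: triethylsilyl triflate, CC[Si](CC)(CC)OS(=O)(=O)C(F)(F)F
Why: Silylation with the triflate and a hindered pyridine avoids conjugate addition of a nucleophilic base to the ynoate, and the silyl ether adds bulk on one side of the later allenolate and prevents premature lactonization.

Step 8
Reactants: 8 (Z)-[(6-bromo-4-methylhex-3-en-1-yl)oxy](tert-butyl)dimethylsilane, 14 methyl (4R)-4-(triethylsilyloxy)hepta-2,5-diynoate
Product: 17 methyl (2Z,4R)-3-[(3Z)-6-(tert-butyldimethylsilyloxy)-3-methylhex-3-en-1-yl]-2-(hydroxymethyl)-4-(triethylsilyloxy)hept-2-en-5-ynoate, via Grignard reagent 15 (not isolated), via magnesium allenolate 16 (not isolated)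
Conditions: Mg, THF, 40 °C; CuBr·SMe2 (20 mol %), 14, THF, −78 °C; CH2O (THF solution from cracked paraformaldehyde), −78 → −45 °C; aq NH4Cl
Reagents that add atoms: formaldehyde, C=O
Why: Copper-catalysed conjugate addition of the Grignard reagent to the alkynoate gives a magnesium allenolate that is trapped at the α-carbon by formaldehyde (tandem conjugate addition–aldol); the electrophile should enter in the plane of the two β-substituents on the side of the unbranched chain, away from the silyloxy-bearing carbon, so the ester ends cis to that carbon (2Z), as lactonization requires.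

Step 9
Reactants: 17 methyl (2Z,4R)-3-[(3Z)-6-(tert-butyldimethylsilyloxy)-3-methylhex-3-en-1-yl]-2-(hydroxymethyl)-4-(triethylsilyloxy)hept-2-en-5-ynoate
Product: 18 methyl (2Z,4R)-2-[(tert-butyldiphenylsilyloxy)methyl]-3-[(3Z)-6-(tert-butyldimethylsilyloxy)-3-methylhex-3-en-1-yl]-4-(triethylsilyloxy)hept-2-en-5-ynoate
Conditions: TBDPSCl, imidazole, CH2Cl2, 0 °C → rt
Reagents that add atoms: tert-butyldiphenylsilyl chloride, CC(C)(C)[Si](Cl)(c1ccccc1)c1ccccc1
Why: Silylation of the primary allylic alcohol installs a group that should survive the acid of step 10 and, unlike an allylic acetate, is inert to nickel(0) in step 12.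

Step 10
Reactants: 18 methyl (2Z,4R)-2-[(tert-butyldiphenylsilyloxy)methyl]-3-[(3Z)-6-(tert-butyldimethylsilyloxy)-3-methylhex-3-en-1-yl]-4-(triethylsilyloxy)hept-2-en-5-ynoate
Product: 20 (5R)-3-[(tert-butyldiphenylsilyloxy)methyl]-4-[(3Z)-6-hydroxy-3-methylhex-3-en-1-yl]-5-(prop-1-yn-1-yl)furan-2(5H)-one, via dihydroxy ester 19 (not isolated)
Conditions: CSA (10 mol %), MeOH/CH2Cl2, 0 °C → rt
Reagents that add atoms: none
Why: Acid-catalysed methanolysis should remove the triethylsilyl and the primary tert-butyldimethylsilyl ethers but not the tert-butyldiphenylsilyl ether, and the freed γ-hydroxyl, held cis to the ester on the tetrasubstituted olefin, lactonizes to the butenolide without base, so C6 is not epimerized.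

Step 11
Reactants: 20 (5R)-3-[(tert-butyldiphenylsilyloxy)methyl]-4-[(3Z)-6-hydroxy-3-methylhex-3-en-1-yl]-5-(prop-1-yn-1-yl)furan-2(5H)-one
Product: 21 (3Z)-6-[(2R)-4-[(tert-butyldiphenylsilyloxy)methyl]-5-oxo-2-(prop-1-yn-1-yl)-2,5-dihydrofuran-3-yl]-4-methylhex-3-enal
Conditions: Dess–Martin periodinane, pyridine, CH2Cl2, 0 °C; used at once
Reagents that add atoms: none
Why: Buffered Dess–Martin oxidation of the homoallylic primary alcohol should give the β,γ-unsaturated aldehyde without moving the Z olefin into conjugation.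

Step 12
Reactants: 21 (3Z)-6-[(2R)-4-[(tert-butyldiphenylsilyloxy)methyl]-5-oxo-2-(prop-1-yn-1-yl)-2,5-dihydrofuran-3-yl]-4-methylhex-3-enal
Product: 23 (3S,6R)-13-(tert-butyldiphenylsilyloxy)-3-(triethylsilyloxy)germacra-1(10)Z,4E,7(11)-trien-12,6-olide, via oxanickelacyclopentene 22 (not isolated)
Conditions: Ni(cod)2 (30 mol %) premixed 1:1 with IMes, Et3SiH (5 equiv), THF, 25 °C, syringe-pump addition of 21 (final 2 mM)
Reagents that add atoms: triethylsilane, CC[SiH](CC)CC
Why: Ni(0)–IMes binds the alkyne and the aldehyde of 21 and couples them oxidatively to oxanickelacyclopentene 22, which forms the C3–C4 bond; σ-bond metathesis of the Ni–O bond with Et3SiH and C–H reductive elimination at C5 then release silyl ether 23 and nickel(0). The closest known reaction type is the nickel/N-heterocyclic-carbene-catalysed reductive alkyne–aldehyde coupling with a silane in its macrocyclizing (ynal) form. The ten-membered carbocycle closes in the endo mode, both alkyne carbons (C4 and C5) becoming ring members, under high dilution. Hydrogen arrives at C5 cis to the new C3–C4 bond, so the C4=C5 olefin is E by mechanism, and the new C3 centre is controlled by C6 (1,4-induction): in the fused nickelacycle the C3–O bond lies in the olefin plane on nickel, the lactone C6–O bond should eclipse the developing C4–CH3 side so that C6–H and not the butenolide faces the bulky Ni–IMes unit, and the tether then reaches C3 from the C7 face, which corresponds to 3S. Regioselectivity (C–C bond at the methyl-bearing C4; bonding at C5 would give a nine-membered ring with an exocyclic ethylidene) is secured by the small carbene, which places the smaller alkyne substituent next to the aldehyde. Chemoselectivity is secured by the tetrasubstituted, weakly coordinating butenolide olefin, by the silyl instead of acyl group on O13, and by the 1:1 premixed catalyst, which leaves no free base to touch C6–H or the skipped enal.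

Step 13
Reactants: 23 (3S,6R)-13-(tert-butyldiphenylsilyloxy)-3-(triethylsilyloxy)germacra-1(10)Z,4E,7(11)-trien-12,6-olide
Product: 24 (3S,6R)-3,13-dihydroxygermacra-1(10)Z,4E,7(11)-trien-12,6-olide
Conditions: HF·pyridine, pyridine, THF, 0 °C → rt
Reagents that add atoms: none
Why: Buffered HF cleaves both silyl ethers through Si–F bond formation without the basicity that could epimerize the γ-position of the butenolide.

Step 14
Reactants: 24 (3S,6R)-3,13-dihydroxygermacra-1(10)Z,4E,7(11)-trien-12,6-olide
Product: 25 (3S,6R)-13-acetoxy-3-hydroxygermacra-1(10)Z,4E,7(11)-trien-12,6-olide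
Conditions: AcCl (1.1 equiv), 2,4,6-collidine, CH2Cl2, −78 °C
Reagents that add atoms: acetyl chloride, CC(Cl)=O
Why: Acylation with acetyl chloride and a hindered pyridine at low temperature should be kinetically selective for the unhindered primary allylic hydroxyl at C13 over the secondary C3 hydroxyl next to the C4 methyl group.

Step 15
Reactants: 25 (3S,6R)-13-acetoxy-3-hydroxygermacra-1(10)Z,4E,7(11)-trien-12,6-olide
Product: 26 (3S,6R)-13-acetoxy-3-propanoyloxygermacra-1(10)Z,4E,7(11)-trien-12,6-olide (target)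
Conditions: (EtCO)2O, pyridine, DMAP (cat.), CH2Cl2, 0 °C
Reagents that add atoms: propionic anhydride, CCC(=O)OC(=O)CC
Why: DMAP-catalysed acylation of the remaining secondary allylic alcohol proceeds with retention at C3 under conditions mild enough to leave C6 and the acetate untouched.

Compound list
1 | 2,3-dihydrofuran | C1=COCC1 | starting material
2 | 5-lithio-2,3-dihydrofuran | [Li]C1=CCCO1 | intermediate
3 | dilithium methyl[(Z)-5-oxidopent-2-en-2-yl]cuprate (copper cis to the CH2CH2O arm) | [Li+].[Li+].[O-]CC/C=C(/C)[Cu-]C | intermediate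
4 | (Z)-4-iodopent-3-en-1-ol | OCC/C=C(/C)I | intermediate
5 | (Z)-tert-butyl[(4-iodopent-3-en-1-yl)oxy]dimethylsilane | CC(C)(C)[Si](C)(C)OCC/C=C(/C)I | intermediate
6 | [(E)-5-(tert-butyldimethylsilyloxy)pent-2-en-2-yl]lithium (lithium cis to the CH2CH2O arm) | CC(C)(C)[Si](C)(C)OCC/C=C(/C)[Li] | intermediate
7 | (Z)-6-(tert-butyldimethylsilyloxy)-3-methylhex-3-en-1-ol | CC(C)(C)[Si](C)(C)OCC/C=C(/C)CCO | intermediate
8 | (Z)-[(6-bromo-4-methylhex-3-en-1-yl)oxy](tert-butyl)dimethylsilane | CC(C)(C)[Si](C)(C)OCC/C=C(/C)CCBr | intermediate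
9 | but-2-yn-1-ol | CC#CCO | starting material
10 | but-2-ynal | CC#CC=O | intermediate
11 | methyl propiolate | C#CC(=O)OC | starting material
12 | methyl 3-(methylzincio)propiolate | COC(=O)C#C[Zn]C | intermediate
13 | methyl (4R)-4-hydroxyhepta-2,5-diynoate | COC(=O)C#C[C@H](O)C#CC | intermediate
14 | methyl (4R)-4-(triethylsilyloxy)hepta-2,5-diynoate | COC(=O)C#C[C@H](O[Si](CC)(CC)CC)C#CC | intermediate
15 | [(Z)-6-(tert-butyldimethylsilyloxy)-3-methylhex-3-en-1-yl]magnesium bromide | CC(C)(C)[Si](C)(C)OCC/C=C(/C)CC[Mg]Br | intermediate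
16 | bromomagnesium allenolate of the conjugate adduct (O-bound; C7=C11=C12 allene) | COC(O[Mg]Br)=C=C(CC/C(C)=C\CCO[Si](C)(C)C(C)(C)C)[C@H](O[Si](CC)(CC)CC)C#CC | intermediate
17 | methyl (2Z,4R)-3-[(3Z)-6-(tert-butyldimethylsilyloxy)-3-methylhex-3-en-1-yl]-2-(hydroxymethyl)-4-(triethylsilyloxy)hept-2-en-5-ynoate | COC(=O)/C(CO)=C(/CC/C(C)=C\CCO[Si](C)(C)C(C)(C)C)[C@H](O[Si](CC)(CC)CC)C#CC | intermediate
18 | methyl (2Z,4R)-2-[(tert-butyldiphenylsilyloxy)methyl]-3-[(3Z)-6-(tert-butyldimethylsilyloxy)-3-methylhex-3-en-1-yl]-4-(triethylsilyloxy)hept-2-en-5-ynoate | COC(=O)/C(CO[Si](c1ccccc1)(c1ccccc1)C(C)(C)C)=C(/CC/C(C)=C\CCO[Si](C)(C)C(C)(C)C)[C@H](O[Si](CC)(CC)CC)C#CC | intermediate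
19 | methyl (2Z,4R)-2-[(tert-butyldiphenylsilyloxy)methyl]-4-hydroxy-3-[(3Z)-6-hydroxy-3-methylhex-3-en-1-yl]hept-2-en-5-ynoate | COC(=O)/C(CO[Si](c1ccccc1)(c1ccccc1)C(C)(C)C)=C(/CC/C(C)=C\CCO)[C@H](O)C#CC | intermediate
20 | (5R)-3-[(tert-butyldiphenylsilyloxy)methyl]-4-[(3Z)-6-hydroxy-3-methylhex-3-en-1-yl]-5-(prop-1-yn-1-yl)furan-2(5H)-one | CC#C[C@H]1OC(=O)C(CO[Si](c2ccccc2)(c2ccccc2)C(C)(C)C)=C1CC/C(C)=C\CCO | intermediate
21 | (3Z)-6-[(2R)-4-[(tert-butyldiphenylsilyloxy)methyl]-5-oxo-2-(prop-1-yn-1-yl)-2,5-dihydrofuran-3-yl]-4-methylhex-3-enal | CC#C[C@H]1OC(=O)C(CO[Si](c2ccccc2)(c2ccccc2)C(C)(C)C)=C1CC/C(C)=C\CC=O | intermediate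
22 | oxanickelacyclopentene: (IMes)Ni bound to C5 and to O3 of the closed ten-membered ring | Cc1cc(C)c(c(C)c1)N1C=C[N+](c2c(C)cc(C)cc2C)=C1[Ni-]1O[C@H]2C/C=C(/C)CCC3=C(CO[Si](c4ccccc4)(c4ccccc4)C(C)(C)C)C(=O)O[C@@H]3/C1=C2\C | intermediate
23 | (3S,6R)-13-(tert-butyldiphenylsilyloxy)-3-(triethylsilyloxy)germacra-1(10)Z,4E,7(11)-trien-12,6-olide | CC[Si](CC)(CC)O[C@H]1C/C=C(/C)CCC2=C(CO[Si](c3ccccc3)(c3ccccc3)C(C)(C)C)C(=O)O[C@@H]2/C=C/1C | intermediate
24 | (3S,6R)-3,13-dihydroxygermacra-1(10)Z,4E,7(11)-trien-12,6-olide | O[C@H]1C/C=C(/C)CCC2=C(CO)C(=O)O[C@@H]2/C=C/1C | intermediate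
25 | (3S,6R)-13-acetoxy-3-hydroxygermacra-1(10)Z,4E,7(11)-trien-12,6-olide | O[C@H]1C/C=C(/C)CCC2=C(COC(C)=O)C(=O)O[C@@H]2/C=C/1C | intermediate
26 | (3S,6R)-13-acetoxy-3-propanoyloxygermacra-1(10)Z,4E,7(11)-trien-12,6-olide | CCC(=O)O[C@H]1C/C=C(/C)CCC2=C(COC(C)=O)C(=O)O[C@@H]2/C=C/1C | target

Total step count: 15. Longest linear sequence: 12 steps (steps 1–4, then 8–15).

Steps most likely to fail

Step 12. Ring closure to a ten-membered ring may be slow compared with oligomerization, nickel(0) may insert into the propargylic C6–O bond of the lactone, and the induction from C6 at the new C3 centre may be weak or of the wrong sense. The fallback replaces the catalytic alkyne coupling by a Nozaki–Hiyama–Kishi closure of a preformed alkenyl iodide under ligand control; it sets out from 18 and comes back at 24. Hydrozirconation of the methyl alkyne of 18 (Cp2Zr(H)Cl, THF, 25 °C; zirconium should settle on the methyl-bearing carbon, away from the branched silyloxy carbon) and iodinolysis should give methyl (2Z,4R,5E)-2-[(tert-butyldiphenylsilyloxy)methyl]-3-[(3Z)-6-(tert-butyldimethylsilyloxy)-3-methylhex-3-en-1-yl]-6-iodo-4-(triethylsilyloxy)hepta-2,5-dienoate F1. CSA in MeOH then removes the triethylsilyl and tert-butyldimethylsilyl groups and closes the lactone to (5R)-3-[(tert-butyldiphenylsilyloxy)methyl]-4-[(3Z)-6-hydroxy-3-methylhex-3-en-1-yl]-5-[(1E)-2-iodoprop-1-en-1-yl]furan-2(5H)-one F2, and Dess–Martin oxidation gives the corresponding iodo aldehyde F3. CrCl2 with a chiral sulfonamide ligand and catalytic NiCl2 (THF/MeCN, high dilution) adds the alkenylchromium(III) species to the aldehyde, forms the same C3–C4 bond with the E olefin already in place, and should give (3S,6R)-13-(tert-butyldiphenylsilyloxy)-3-hydroxygermacra-1(10)Z,4E,7(11)-trien-12,6-olide F4. HF·pyridine then gives 24.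

Step 8. The magnesium allenolate may be protonated or may lose its geometric bias before it captures formaldehyde, and the Grignard reagent may attack the ester directly. The fallback separates the two bond formations; it sets out from 14 (with Grignard reagent 15 made from 8 as before) and comes back at 17. Reagent 15 is converted into the organocopper reagent with one equivalent of CuBr·SMe2 and added syn to 14 at −78 °C. The alkenylcopper, which holds its geometry at this temperature, is quenched with iodine to give methyl (2E,4R)-3-[(3Z)-6-(tert-butyldimethylsilyloxy)-3-methylhex-3-en-1-yl]-2-iodo-4-(triethylsilyloxy)hept-2-en-5-ynoate F5. Stille coupling of F5 with (tributylstannyl)methanol (Pd2(dba)3, AsPh3, CuI, DMF, 40 °C) proceeds with retention and should give 17.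

Step 14. Discrimination between the two allylic hydroxyls may be poor (diacylation, or acylation at C3). The fallback replaces kinetic acylation by protecting-group differentiation; it sets out from 24 and comes back at 26. TBSCl (1.05 equiv) with imidazole in CH2Cl2 at −20 °C should silylate only the primary hydroxyl and give (3S,6R)-13-(tert-butyldimethylsilyloxy)-3-hydroxygermacra-1(10)Z,4E,7(11)-trien-12,6-olide F6. Propionic anhydride, pyridine and DMAP give its 3-propionate F7, HF·pyridine gives (3S,6R)-13-hydroxy-3-propanoyloxygermacra-1(10)Z,4E,7(11)-trien-12,6-olide F8, and acetic anhydride in pyridine gives 26.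

Further compounds
F1 | step 12 | methyl (2Z,4R,5E)-2-[(tert-butyldiphenylsilyloxy)methyl]-3-[(3Z)-6-(tert-butyldimethylsilyloxy)-3-methylhex-3-en-1-yl]-6-iodo-4-(triethylsilyloxy)hepta-2,5-dienoate | COC(=O)/C(CO[Si](c1ccccc1)(c1ccccc1)C(C)(C)C)=C(/CC/C(C)=C\CCO[Si](C)(C)C(C)(C)C)[C@H](O[Si](CC)(CC)CC)/C=C(\C)I
F2 | step 12 | (5R)-3-[(tert-butyldiphenylsilyloxy)methyl]-4-[(3Z)-6-hydroxy-3-methylhex-3-en-1-yl]-5-[(1E)-2-iodoprop-1-en-1-yl]furan-2(5H)-one | I/C(C)=C/[C@H]1OC(=O)C(CO[Si](c2ccccc2)(c2ccccc2)C(C)(C)C)=C1CC/C(C)=C\CCO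
F3 | step 12 | (3Z)-6-[(2R)-4-[(tert-butyldiphenylsilyloxy)methyl]-2-[(1E)-2-iodoprop-1-en-1-yl]-5-oxo-2,5-dihydrofuran-3-yl]-4-methylhex-3-enal | I/C(C)=C/[C@H]1OC(=O)C(CO[Si](c2ccccc2)(c2ccccc2)C(C)(C)C)=C1CC/C(C)=C\CC=O
F4 | step 12 | (3S,6R)-13-(tert-butyldiphenylsilyloxy)-3-hydroxygermacra-1(10)Z,4E,7(11)-trien-12,6-olide | O[C@H]1C/C=C(/C)CCC2=C(CO[Si](c3ccccc3)(c3ccccc3)C(C)(C)C)C(=O)O[C@@H]2/C=C/1C
F5 | step 8 | methyl (2E,4R)-3-[(3Z)-6-(tert-butyldimethylsilyloxy)-3-methylhex-3-en-1-yl]-2-iodo-4-(triethylsilyloxy)hept-2-en-5-ynoate | COC(=O)/C(I)=C(/CC/C(C)=C\CCO[Si](C)(C)C(C)(C)C)[C@H](O[Si](CC)(CC)CC)C#CC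
F6 | step 14 | (3S,6R)-13-(tert-butyldimethylsilyloxy)-3-hydroxygermacra-1(10)Z,4E,7(11)-trien-12,6-olide | O[C@H]1C/C=C(/C)CCC2=C(CO[Si](C)(C)C(C)(C)C)C(=O)O[C@@H]2/C=C/1C
F7 | step 14 | (3S,6R)-13-(tert-butyldimethylsilyloxy)-3-propanoyloxygermacra-1(10)Z,4E,7(11)-trien-12,6-olide | CCC(=O)O[C@H]1C/C=C(/C)CCC2=C(CO[Si](C)(C)C(C)(C)C)C(=O)O[C@@H]2/C=C/1C
F8 | step 14 | (3S,6R)-13-hydroxy-3-propanoyloxygermacra-1(10)Z,4E,7(11)-trien-12,6-olide | CCC(=O)O[C@H]1C/C=C(/C)CCC2=C(CO)C(=O)O[C@@H]2/C=C/1C
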